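Retrosynthesis (cyclopenta[c]pyran numbering: C1 carries the coumarin, O2, C3 carries the acyl group, C4, C4a, C5, C6, C7 carries a methyl, C7a): cut first the C3–acyl bond (acylation of a C3 stannane made from the enol phosphate of a δ-lactone), then O2–C3 (lactone from a C1,C3-diol), then C1–C3' of the coumarin (3-magnesiated coumarin plus a C1 aldehyde).
What remains is a cyclopentane in which C7 (methyl) and C4a (bearing C4) stand trans on either side of C7a. This is the 2-methyl/5-isopropenyl pattern of trans-dihydrocarvone, so C7–C7a is cut as a ring contraction: in carvone numbering C7 = C2, C7a = C6, C4a = C5, C1 = the ketone carbon, and the isopropenyl group already holds C4, C3 and the 4-methyl.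
Forward: the cyclopentane arises first (photochemical Wolff contraction of 6-diazo-trans-dihydrocarvone), the coumarin is joined at C1, the pyran ring is closed through O2–C3 by oxidative lactonisation, and the 3-methylbutanoyl group is attached last.
Stereochemistry: C4a is the stereocentre of (S)-carvone; C7 comes from enolate protonation to the trans ketone and is retained in the 1,2-shift; C7a from kinetic protonation of the ester enol on the face away from the isopropenyl group; C1 from Felkin–Anh addition to the aldehyde.

Key step: step 3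

Assumption: metal alkoxides, enolates and aluminate adducts that are only hydrolysed to the stated product on work-up are taken as forms of that product and carry no number of their own; (S)-carvone, 2'-hydroxy-6'-methylacetophenone and 3-methylbutanoyl chloride are taken as purchasable.

Step 1
Reactants: 1 (S)-carvone
Product: 2 (2S,5S)-2-methyl-5-(prop-1-en-2-yl)cyclohexan-1-one (trans-dihydrocarvone)
Conditions: LiBH(s-Bu)3, THF, −78 °C; then H2O
Reagents that add atoms: none
Why: Conjugate hydride reduction of the β-unsubstituted enone by the hindered trialkylborohydride gives the enolate, and its axial protonation on work-up sets the methyl-bearing carbon (future C7) with the methyl group equatorial and trans to the untouched isopropenyl group, which is also the more stable arrangement.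

Step 2
Reactants: 2 trans-dihydrocarvone
Product: 5 (3R,6S)-2-diazo-6-methyl-3-(prop-1-en-2-yl)cyclohexan-1-one (6-diazo-trans-dihydrocarvone), via lithium enolate 3 (not isolated), via trifluoroacetyl ketone 4 (not isolated)
Conditions: LiN(SiMe3)2, THF, −78 °C; CF3CO2CH2CF3; aq HCl; then CH3SO2N3, Et3N, H2O, MeCN, rt
Reagents that add atoms: lithium bis(trimethylsilyl)amide, [Li+].C[Si](C)(C)[N-][Si](C)(C)C (lithium of 3 only); 2,2,2-trifluoroethyl trifluoroacetate, O=C(OCC(F)(F)F)C(F)(F)F (trifluoroacetyl group of 4 only); methanesulfonyl azide, CS(=O)(=O)N=[N+]=[N-] (the two diazo nitrogens of 5)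
Why: Detrifluoroacetylative diazo transfer (Claisen trifluoroacetylation followed by Regitz-type diazo transfer): the amide base removes a proton from the less substituted α-methylene (future C7a) under kinetic control, acylation activates only that carbon, and the sulfonyl azide then exchanges the trifluoroacetyl group for N2 without touching either stereocentre.

Step 3
Reactants: 5 6-diazo-trans-dihydrocarvone
Product: 8 methyl (1R,2S,5S)-2-methyl-5-(prop-1-en-2-yl)cyclopentane-1-carboxylate, via ketene 6 (not isolated), via ester enol 7 (not isolated)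
Conditions: hν (medium-pressure mercury lamp, Pyrex filter), MeOH, −30 °C to rt
Reagents that add atoms: methanol, CO
Why: Excitation of the diazoketone, held s-cis by the ring, expels N2 while the bond from the carbonyl carbon to the methyl-bearing carbon shifts to the diazo carbon, so that the methyl-bearing carbon (future C7) bonds to the former diazo carbon (future C7a) and the old carbonyl carbon leaves the ring as a ketene that methanol traps as the ester enol. The closest known reaction type is the photochemical Wolff rearrangement of cyclic α-diazoketones in an alcohol, the standard one-carbon ring contraction to cycloalkanecarboxylates. The cyclopentane is closed by a 1,2-alkyl shift that contracts the six-membered ring (no chain cyclisation is involved), which forms the C7–C7a bond and extrudes C1 as the ester carbon. The migrating carbon moves with retention, so C7 and C4a keep their trans relation, and the new centre C7a is set when the ester enol is protonated on the face of the small methyl group, anti to the isopropenyl group that allylic strain holds over the other face, which places the ester cis to the isopropenyl group. The step needs rearrangement to win over 1,2-hydride shift and O–H insertion, which the enforced s-cis geometry and direct irradiation without a metal catalyst should secure, and it needs the kinetic protonation to survive, which the absence of base secures.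

Step 4
Reactants: 8 methyl ester
Product: 9 (1R,2S,5S)-2-methyl-5-(prop-1-en-2-yl)cyclopentane-1-carbaldehyde
Conditions: i-Bu2AlH (1 equiv), CH2Cl2, −78 °C; then MeOH, aq potassium sodium tartrate; used crude
Reagents that add atoms: none
Why: Partial reduction of an ester with i-Bu2AlH at −78 °C stops at the aluminium hemiacetal, which releases the aldehyde only on work-up, and the non-basic low-temperature conditions keep the α-stereocentre (future C7a) intact.

Step 5
Reactants: 10 2'-hydroxy-6'-methylacetophenone
Product: 12 4-hydroxy-5-methyl-2H-chromen-2-one, via keto ester 11 (not isolated)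
Conditions: NaH, (EtO)2CO, toluene, 110 °C; then aq HCl
Reagents that add atoms: diethyl carbonate, CCOC(=O)OCC
Why: Claisen-type C-acylation of the ketone enolate by diethyl carbonate followed by lactonisation onto the phenoxide is the standard synthesis of 4-hydroxycoumarins from 2-hydroxyacetophenones.

Step 6
Reactants: 12 4-hydroxy-5-methylcoumarin
Product: 13 4-(methoxymethoxy)-5-methyl-2H-chromen-2-one
Conditions: MeOCH2Cl, i-Pr2NEt, CH2Cl2, 0 °C to rt
Reagents that add atoms: chloromethyl methyl ether, COCCl
Why: Williamson-type O-alkylation of the vinylogous acid by the hard electrophile MeOCH2Cl gives the 4-alkoxycoumarin, which masks the acidic hydroxyl and keeps C3 from reacting as an enol until the last step.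

Step 7
Reactants: 13 MOM-protected coumarin
Product: 14 3-bromo-4-(methoxymethoxy)-5-methyl-2H-chromen-2-one
Conditions: N-bromosuccinimide, MeCN, rt, dark
Reagents that add atoms: N-bromosuccinimide, O=C1CCC(=O)N1Br
Why: Electrophilic bromination (addition–elimination) of the push–pull enol ether takes place at C3, the only nucleophilic position of the pyranone ring, and provides the handle for metalation.

Step 8
Reactants: 14 3-bromocoumarin; 9 aldehyde
Product: 16 3-{(S)-hydroxy[(1R,2S,5S)-2-methyl-5-(prop-1-en-2-yl)cyclopentyl]methyl}-4-(methoxymethoxy)-5-methyl-2H-chromen-2-one, via coumarinyl Grignard reagent 15 (not isolated)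
Conditions: 14, i-PrMgCl·LiCl, THF, −40 °C; then 9, −40 to 0 °C; aq NH4Cl
Reagents that add atoms: isopropylmagnesium chloride–lithium chloride, CC(C)[Mg]Cl.[Li+].[Cl-] (MgCl of 15 only)
Why: Bromine–magnesium exchange on the electron-poor alkenyl bromide gives a 3-magnesiated coumarin whose Grignard addition to the aldehyde follows the Felkin–Anh model, the nucleophile arriving anti to the ring carbon that bears the cis isopropenyl group and past the α-hydrogen, which sets C1 as (S).

Step 9
Reactants: 16 carbinol
Product: 18 3-{(S)-hydroxy[(1R,2R,5S)-2-(1-hydroxypropan-2-yl)-5-methylcyclopentyl]methyl}-4-(methoxymethoxy)-5-methyl-2H-chromen-2-one (both side-chain epimers), via alkylborane 17 (not isolated)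
Conditions: 9-BBN dimer (excess), THF, 0 °C to rt; then NaBO3·4H2O, THF/H2O, rt
Reagents that add atoms: 9-borabicyclo[3.3.1]nonane, B1C2CCCC1CCC2 (boryl group of 17 only); sodium perborate tetrahydrate, [Na+].[Na+].O[B-]1(O)OO[B-](O)(O)OO1 (oxygen of the new hydroxyl)
Why: Anti-Markovnikov hydroboration–oxidation of the 1,1-disubstituted alkene with the bulky borane and a mild perborate work-up gives the primary alcohol without touching the coumarin lactone or the MOM ether, and the new C4 centre is left uncontrolled because it becomes trigonal again in step 11.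

Step 10
Reactants: 18 diol
Product: 21 (1S,4aS,7S,7aR)-1-[4-(methoxymethoxy)-5-methyl-2-oxo-2H-chromen-3-yl]-4,7-dimethylhexahydrocyclopenta[c]pyran-3(1H)-one (both C4 epimers), via hydroxy aldehyde 19 (not isolated), via lactol 20 (not isolated)
Conditions: 2,2,6,6-tetramethylpiperidin-1-oxyl (TEMPO, cat.), PhI(OAc)2, CH2Cl2, rt
Reagents that add atoms: none
Why: Oxoammonium (TEMPO) oxidation is selective for the primary alcohol, the resulting aldehyde is captured by the cis-disposed C1 hydroxyl as the six-membered lactol (6-exo-trig) and a second oxidation gives the δ-lactone, which closes the pyran ring through O2–C3 and leaves C1 untouched.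

Step 11
Reactants: 21 lactone
Product: 23 diphenyl (1S,4aS,7S,7aR)-1-[4-(methoxymethoxy)-5-methyl-2-oxo-2H-chromen-3-yl]-4,7-dimethyl-1,4a,5,6,7,7a-hexahydrocyclopenta[c]pyran-3-yl phosphate, via potassium enolate 22 (not isolated)
Conditions: (PhO)2P(O)Cl, then KN(SiMe3)2, THF/DMPU, −78 °C
Reagents that add atoms: potassium bis(trimethylsilyl)amide, [K+].C[Si](C)(C)[N-][Si](C)(C)C (potassium of 22 only); diphenyl chlorophosphate, O=P(Cl)(Oc1ccccc1)Oc1ccccc1
Why: Enolisation of the lactone toward C4 in the presence of the chlorophosphate (internal quench) gives O-phosphorylation to the cyclic ketene acetal phosphate, which removes the uncontrolled C4 centre and turns C3 into a cross-coupling site.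

Step 12
Reactants: 23 enol phosphate
Product: 24 4-(methoxymethoxy)-5-methyl-3-[(1S,4aS,7S,7aR)-4,7-dimethyl-3-(trimethylstannyl)-1,4a,5,6,7,7a-hexahydrocyclopenta[c]pyran-1-yl]-2H-chromen-2-one
Conditions: Me3SnSnMe3, Pd(PPh3)4 (cat.), LiCl, THF, 65 °C
Reagents that add atoms: hexamethylditin, C[Sn](C)(C)[Sn](C)(C)C
Why: Palladium-catalysed coupling of lactone-derived ketene acetal phosphates with hexamethylditin (a Stille-type stannylation assisted by chloride) is an established route to cyclic α-alkoxyvinylstannanes.

Step 13
Reactants: 24 vinylstannane; 25 3-methylbutanoyl chloride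
Product: 26 3-[(1S,4aS,7S,7aR)-4,7-dimethyl-3-(3-methylbutanoyl)-1,4a,5,6,7,7a-hexahydrocyclopenta[c]pyran-1-yl]-4-(methoxymethoxy)-5-methyl-2H-chromen-2-one
Conditions: 25, Pd2(dba)3 (cat.), P(2-furyl)3, 2,6-di-tert-butyl-4-methylpyridine, THF, 50 °C
Reagents that add atoms: 3-methylbutanoyl chloride (compound 25, also listed as reactant), CC(C)CC(Cl)=O
Why: Stille ketone synthesis: oxidative addition of the acid chloride to zerovalent palladium, transmetalation of the α-alkoxyvinylstannane and reductive elimination give the α-alkoxy enone under neutral conditions that spare the coumarin lactone and the MOM ether.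

Step 14
Reactants: 26 MOM-protected target
Product: 27 4-hydroxy-5-methyl-3-[(1S,4aS,7S,7aR)-4,7-dimethyl-3-(3-methylbutanoyl)-1,4a,5,6,7,7a-hexahydrocyclopenta[c]pyran-1-yl]-2H-chromen-2-one (CNP0124891.1)
Conditions: CF3CO2H, CH2Cl2, 0 °C; then H2O
Reagents that add atoms: none
Why: Acidolysis of the vinylogous MOM ester, an acetal far more labile than the acyl-deactivated enol ether of the pyran ring, frees the 4-hydroxycoumarin at low temperature in a non-nucleophilic medium so that the C1–O2 bond is not ionised.

Compound list
1 | (S)-carvone, (5S)-2-methyl-5-(prop-1-en-2-yl)cyclohex-2-en-1-one | CC1=CC[C@H](C(C)=C)CC1=O | starting material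
2 | trans-dihydrocarvone, (2S,5S)-2-methyl-5-(prop-1-en-2-yl)cyclohexan-1-one | C[C@H]1CC[C@H](C(C)=C)CC1=O | intermediate
3 | kinetic enolate of 2, lithium (3S,6S)-6-methyl-3-(prop-1-en-2-yl)cyclohex-1-en-1-olate | C[C@H]1CC[C@H](C(C)=C)C=C1[O-].[Li+] | intermediate
4 | (3S,6S)-6-methyl-3-(prop-1-en-2-yl)-2-(trifluoroacetyl)cyclohexan-1-one (C2 epimers, largely enolised) | C[C@H]1CC[C@H](C(C)=C)C(C(=O)C(F)(F)F)C1=O | intermediate
5 | 6-diazo-trans-dihydrocarvone, (3R,6S)-2-diazo-6-methyl-3-(prop-1-en-2-yl)cyclohexan-1-one | C[C@H]1CC[C@H](C(C)=C)C(=[N+]=[N-])C1=O | intermediate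
6 | trans-2-methyl-5-(prop-1-en-2-yl)cyclopentylidene ketene (both centres as in 5) | O=C=C1[C@@H](C(C)=C)CC[C@@H]1C | intermediate
7 | enol (ketene hemiacetal) of ester 8, methoxy[trans-2-methyl-5-(prop-1-en-2-yl)cyclopentylidene]methanol | COC(O)=C1[C@@H](C(C)=C)CC[C@@H]1C | intermediate
8 | methyl (1R,2S,5S)-2-methyl-5-(prop-1-en-2-yl)cyclopentane-1-carboxylate (ester cis to isopropenyl, trans to methyl) | COC(=O)[C@H]1[C@@H](C(C)=C)CC[C@@H]1C | intermediate
9 | (1R,2S,5S)-2-methyl-5-(prop-1-en-2-yl)cyclopentane-1-carbaldehyde | O=C[C@H]1[C@@H](C(C)=C)CC[C@@H]1C | intermediate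
10 | 2'-hydroxy-6'-methylacetophenone, 1-(2-hydroxy-6-methylphenyl)ethan-1-one | CC(=O)c1c(C)cccc1O | starting material
11 | ethyl 3-(2-hydroxy-6-methylphenyl)-3-oxopropanoate (present as its sodium salt) | CCOC(=O)CC(=O)c1c(C)cccc1O | intermediate
12 | 4-hydroxy-5-methyl-2H-chromen-2-one | Cc1cccc2oc(=O)cc(O)c12 | intermediate
13 | 4-(methoxymethoxy)-5-methyl-2H-chromen-2-one | COCOc1cc(=O)oc2cccc(C)c12 | intermediate
14 | 3-bromo-4-(methoxymethoxy)-5-methyl-2H-chromen-2-one | COCOc1c(Br)c(=O)oc2cccc(C)c12 | intermediate
15 | [4-(methoxymethoxy)-5-methyl-2-oxo-2H-chromen-3-yl]magnesium chloride (LiCl complex) | COCOc1c([Mg]Cl)c(=O)oc2cccc(C)c12 | intermediate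
16 | 3-{(S)-hydroxy[(1R,2S,5S)-2-methyl-5-(prop-1-en-2-yl)cyclopentyl]methyl}-4-(methoxymethoxy)-5-methyl-2H-chromen-2-one | O[C@H](c1c(OCOC)c2c(C)cccc2oc1=O)[C@H]1[C@@H](C(C)=C)CC[C@@H]1C | intermediate
17 | B-alkyl-9-borabicyclo[3.3.1]nonane adduct of 16 (boron on the terminal carbon of the former isopropenyl group, hydroxyl shown free) | O[C@H](c1c(OCOC)c2c(C)cccc2oc1=O)[C@H]1[C@@H](C(C)CB2C3CCCC2CCC3)CC[C@@H]1C | intermediate
18 | 3-{(S)-hydroxy[(1R,2R,5S)-2-(1-hydroxypropan-2-yl)-5-methylcyclopentyl]methyl}-4-(methoxymethoxy)-5-methyl-2H-chromen-2-one (both side-chain epimers) | O[C@H](c1c(OCOC)c2c(C)cccc2oc1=O)[C@H]1[C@@H](C(C)CO)CC[C@@H]1C | intermediate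
19 | hydroxy aldehyde from 18 (primary alcohol oxidised to the aldehyde, ring centres and carbinol as in 18) | O[C@H](c1c(OCOC)c2c(C)cccc2oc1=O)[C@H]1[C@@H](C(C)C=O)CC[C@@H]1C | intermediate
20 | 3-[(1S,4aS,7S,7aR)-3-hydroxy-4,7-dimethyloctahydrocyclopenta[c]pyran-1-yl]-4-(methoxymethoxy)-5-methyl-2H-chromen-2-one (C3 and C4 epimers) | CC1C(O)O[C@H](c2c(OCOC)c3c(C)cccc3oc2=O)[C@H]2[C@@H]1CC[C@@H]2C | intermediate
21 | (1S,4aS,7S,7aR)-1-[4-(methoxymethoxy)-5-methyl-2-oxo-2H-chromen-3-yl]-4,7-dimethylhexahydrocyclopenta[c]pyran-3(1H)-one (both C4 epimers, cis-fused) | CC1C(=O)O[C@H](c2c(OCOC)c3c(C)cccc3oc2=O)[C@H]2[C@@H]1CC[C@@H]2C | intermediate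
22 | potassium enolate of lactone 21 (C3–O–, C3=C4) | [K+].CC1=C([O-])O[C@H](c2c(OCOC)c3c(C)cccc3oc2=O)[C@H]2[C@@H]1CC[C@@H]2C | intermediate
23 | diphenyl (1S,4aS,7S,7aR)-1-[4-(methoxymethoxy)-5-methyl-2-oxo-2H-chromen-3-yl]-4,7-dimethyl-1,4a,5,6,7,7a-hexahydrocyclopenta[c]pyran-3-yl phosphate | CC1=C(OP(=O)(Oc2ccccc2)Oc2ccccc2)O[C@H](c2c(OCOC)c3c(C)cccc3oc2=O)[C@H]2[C@@H]1CC[C@@H]2C | intermediate
24 | 4-(methoxymethoxy)-5-methyl-3-[(1S,4aS,7S,7aR)-4,7-dimethyl-3-(trimethylstannyl)-1,4a,5,6,7,7a-hexahydrocyclopenta[c]pyran-1-yl]-2H-chromen-2-one | CC1=C([Sn](C)(C)C)O[C@H](c2c(OCOC)c3c(C)cccc3oc2=O)[C@H]2[C@@H]1CC[C@@H]2C | intermediate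
25 | 3-methylbutanoyl chloride (isovaleryl chloride) | CC(C)CC(Cl)=O | starting material
26 | 3-[(1S,4aS,7S,7aR)-4,7-dimethyl-3-(3-methylbutanoyl)-1,4a,5,6,7,7a-hexahydrocyclopenta[c]pyran-1-yl]-4-(methoxymethoxy)-5-methyl-2H-chromen-2-one | CC1=C(C(=O)CC(C)C)O[C@H](c2c(OCOC)c3c(C)cccc3oc2=O)[C@H]2[C@@H]1CC[C@@H]2C | intermediate
27 | 4-hydroxy-5-methyl-3-[(1S,4aS,7S,7aR)-4,7-dimethyl-3-(3-methylbutanoyl)-1,4a,5,6,7,7a-hexahydrocyclopenta[c]pyran-1-yl]-2H-chromen-2-one (CNP0124891.1) | CC1=C(C(=O)CC(C)C)O[C@H](c2c(O)c3c(C)cccc3oc2=O)[C@H]2[C@@H]1CC[C@@H]2C | target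

Total step count: 14 (11 on the main line, 3 for the coumarin fragment).
Longest linear sequence: 11 steps (steps 1–4 and 8–14) from (S)-carvone.

Steps most likely to fail

Risk 1, step 3. The protonation of ester enol 7 may show poor facial selectivity, because methyl and isopropenyl do not differ greatly in size. Ester 8 would then be accompanied by its epimer at the ester-bearing carbon, and no later step of the main route can repair this. The fallback sets out from 8 as the epimer mixture and returns at 18. Hydroboration–oxidation of the isopropenyl group (9-BBN, then NaBO3·4H2O) gives the hydroxy ester F1. Heating with DBU in toluene lactonises it and equilibrates the ring-fusion carbon next to the carbonyl; this should converge on the cis-fused lactone F2 with the methyl group trans to the carbonyl carbon, the arrangement favoured in the nepetalactone series. Reduction with i-Bu2AlH at −78 °C gives the lactol F3. An excess of Grignard reagent 15 opens the lactol through its hydroxy aldehyde form and gives diol 18 directly, after which step 10 follows. C7a is then under thermodynamic instead of kinetic control.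

Risk 2, step 8. The addition of 15 to 9 may proceed with poor facial selectivity, since the aldehyde is flanked by two ring carbons that differ only in their cis substituent, so both C1 carbinols would form. The fallback sets out from 16 as the carbinol mixture and returns at 16. Oxidation with Dess–Martin periodinane gives the ketone F4. Corey–Bakshi–Shibata reduction with 1-methyl-3,3-diphenyltetrahydro-1H,3H-pyrrolo[1,2-c][1,3,2]oxazaborole of the appropriate hand and catecholborane at low temperature then sets C1 under reagent control. With the coumarinyl group as the large substituent the enantiomer so chosen should return the (S)-carbinol 16, and catecholborane leaves the isopropenyl group alone.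

Risk 3, step 12. Oxidative addition into the tetrasubstituted ketene acetal phosphate may be slow, and the stannane may be lost by protodestannylation during isolation. The fallback sets out from 23 and returns at 26. Palladium-catalysed aminocarbonylation of 23 (Pd(PPh3)4, CO, MeNHOMe·HCl, Et3N, DMF) gives the Weinreb amide F5. Isobutylmagnesium bromide, made from 1-bromo-2-methylpropane and magnesium, adds once to this amide at −78 °C and gives ketone 26. The acyl carbon then comes from CO, the isobutyl group enters as a nucleophile, and no tin intermediate is needed.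

Further compounds
F1 | step 3 | methyl (1RS,2R,5S)-2-[(2RS)-1-hydroxypropan-2-yl]-5-methylcyclopentane-1-carboxylate | COC(=O)C1[C@@H](C(C)CO)CC[C@@H]1C
F2 | step 3 | (4RS,4aR,7S,7aR)-4,7-dimethylhexahydrocyclopenta[c]pyran-1(3H)-one | CC1COC(=O)[C@H]2[C@@H]1CC[C@@H]2C
F3 | step 3 | (4RS,4aR,7S,7aR)-4,7-dimethyloctahydrocyclopenta[c]pyran-1-ol (both anomers) | CC1COC(O)[C@H]2[C@@H]1CC[C@@H]2C
F4 | step 8 | 4-(methoxymethoxy)-5-methyl-3-[(1R,2S,5S)-2-methyl-5-(prop-1-en-2-yl)cyclopentane-1-carbonyl]-2H-chromen-2-one | O=C(c1c(OCOC)c2c(C)cccc2oc1=O)[C@H]1[C@@H](C(C)=C)CC[C@@H]1C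
F5 | step 12 | (1S,4aS,7S,7aR)-N-methoxy-1-[4-(methoxymethoxy)-5-methyl-2-oxo-2H-chromen-3-yl]-N,4,7-trimethyl-1,4a,5,6,7,7a-hexahydrocyclopenta[c]pyran-3-carboxamide | CC1=C(C(=O)N(C)OC)O[C@H](c2c(OCOC)c3c(C)cccc3oc2=O)[C@H]2[C@@H]1CC[C@@H]2C
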